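**Retrosynthetic overview**
1. Late stage: the C3 ester is introduced as an epoxy ester and opened with HCl last; the C4 acetate and the C11 carbinol (acetone aldol at C7, then conjugation to the 6-en-8-one) are set on a 3β,4α-dioxygenated decalin.
2. Structural feature used: ring B (C5–C10) is a cyclohexenone whose carbonyl C8 lies between C9, the methylene on quaternary C10, and C7. Removing C8 as CO leaves a vinylcyclopropane (three-membered ring C5–C9–C10, vinyl C6=C7 on C5), so ring B is closed by a metal-catalysed [5+1] carbonylation.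
3. The vinylcyclopropane comes from a ring A diene (C10=C5–C6=C7) by C4–OH-directed Simmons–Smith methylenation, which fixes C10; the diene comes from the enol triflate of a C5 ketone and a vinylstannane.
4. Ring A stereocentres: C3 by CBS reduction of 2-methylcyclohex-2-en-1-one, C4 by osmylation anti to the C3 silyloxy group; the acid side chain by Sharpless epoxidation.
5. Ring order: ring A (purchased carbocycle), then the cyclopropane, then ring B.

Key step: step 11

Remark on numbering: eudesmane numbering is used in the explanations (ring A: C1–C5 and C10; ring B: C5–C10; C11 is the carbinol carbon on C7; primed numbers for the butanoate).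
Remark on the side chain: chloride opens a 2,3-epoxy-2-methylbutanoate at C3′ with inversion, so the (2R,3S)-chlorohydrin requires the trans (2S,3R)-epoxide, which is the epoxide of the (E)-acid, tiglic acid. The (Z)-acid would give the C3′ epimer, so tiglic acid is the starting material.
Assumption: 2-methylcyclohex-2-en-1-one, tiglic acid, carbon monoxide and the reagents named are commercial.

Step 1
Reactants: 1 2-methylcyclohex-2-en-1-one
Product: 2 (1S)-2-methylcyclohex-2-en-1-ol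
Conditions: (R)-2-methyl-CBS-oxazaborolidine (10 mol %), BH3·SMe2, THF, −20 °C; aqueous work-up
Reagents that add atoms: none
Why: Corey–Bakshi–Shibata reduction, in which the oxazaborolidine–borane complex distinguishes the α-methylvinyl flank (large) from the ring CH2 (small), so the (R)-catalyst should give the (S)-allylic alcohol that becomes C3.

Step 2
Reactants: 2 (1S)-2-methylcyclohex-2-en-1-ol
Product: 3 tert-butyldimethyl{[(1S)-2-methylcyclohex-2-en-1-yl]oxy}silane
Conditions: TBSCl, imidazole, DMF, rt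
Reagents that add atoms: tert-butyldimethylsilyl chloride, CC(C)(C)[Si](C)(C)Cl
Why: Imidazole-promoted silylation of a secondary alcohol, which installs the bulky allylic ether that steers the osmylation and protects C3–O until step 16.

Step 3
Reactants: 3 tert-butyldimethyl{[(1S)-2-methylcyclohex-2-en-1-yl]oxy}silane
Product: 4 (1S,2S,3S)-3-[(tert-butyldimethylsilyl)oxy]-2-methylcyclohexane-1,2-diol
Conditions: OsO4 (2 mol %), NMO, acetone/H2O, rt
Reagents that add atoms: N-methylmorpholine N-oxide, C[N+]1([O-])CCOCC1; water, O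
Why: Catalytic syn-dihydroxylation in which OsO4 attacks the face opposite the pseudoaxial allylic silyloxy group (the empirical rule for allylic ethers), so the tertiary C4 hydroxyl is set trans to the C3 oxygen.

Step 4
Reactants: 4 (1S,2S,3S)-3-[(tert-butyldimethylsilyl)oxy]-2-methylcyclohexane-1,2-diol
Product: 5 (2R,3S)-3-[(tert-butyldimethylsilyl)oxy]-2-hydroxy-2-methylcyclohexan-1-one
Conditions: IBX, DMSO, rt
Reagents that add atoms: none
Why: IBX oxidation of the secondary alcohol of a 1,2-diol to the α-ketol without C–C cleavage, the tertiary carbinol being inert; the new carbonyl is C5.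

Step 5
Reactants: 5 (2R,3S)-3-[(tert-butyldimethylsilyl)oxy]-2-hydroxy-2-methylcyclohexan-1-one
Product: 6 (2R,3S)-3-[(tert-butyldimethylsilyl)oxy]-2-methyl-2-[(trimethylsilyl)oxy]cyclohexan-1-one
Conditions: TMSCl, imidazole, DMF, rt
Reagents that add atoms: chlorotrimethylsilane, C[Si](C)(C)Cl
Why: Silylation of the tertiary α-ketol hydroxyl, so that the two enolate steps run on a mono-anion without α-ketol rearrangement or O-sulfonylation.

Step 6
Reactants: 6 (2R,3S)-3-[(tert-butyldimethylsilyl)oxy]-2-methyl-2-[(trimethylsilyl)oxy]cyclohexan-1-one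
Product: 8 (2R,3S)-3-[(tert-butyldimethylsilyl)oxy]-2,6-dimethyl-2-[(trimethylsilyl)oxy]cyclohexan-1-one (C6 epimers), via lithium enolate 7 (not isolated)
Conditions: LiN(iPr)2, THF, −78 °C; MeI, −78 → −20 °C
Reagents that add atoms: iodomethane, CI
Why: Enolate alkylation that can only occur at C10 because C4 is quaternary; the configuration of the new centre is irrelevant since it becomes trigonal in step 7.

Step 7
Reactants: 8 (2R,3S)-3-[(tert-butyldimethylsilyl)oxy]-2,6-dimethyl-2-[(trimethylsilyl)oxy]cyclohexan-1-one (C6 epimers)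
Product: 10 (5S,6R)-5-[(tert-butyldimethylsilyl)oxy]-2,6-dimethyl-6-[(trimethylsilyl)oxy]cyclohex-1-en-1-yl trifluoromethanesulfonate, via potassium enolate 9 (not isolated)
Conditions: KN(SiMe3)2, THF, −78 → 0 °C; PhNTf2, −78 °C → rt
Reagents that add atoms: N-phenylbis(trifluoromethanesulfonimide), O=S(=O)(N(c1ccccc1)S(=O)(=O)C(F)(F)F)C(F)(F)F
Why: Enolate O-triflation; only one enolate can form, so the C5=C10 double bond is placed unambiguously and both C10 epimers converge.

Step 8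
Reactants: 10 (5S,6R)-5-[(tert-butyldimethylsilyl)oxy]-2,6-dimethyl-6-[(trimethylsilyl)oxy]cyclohex-1-en-1-yl trifluoromethanesulfonate
Product: 11 tert-butyl{[(1S,2S)-3-ethenyl-2,4-dimethyl-2-[(trimethylsilyl)oxy]cyclohex-3-en-1-yl]oxy}dimethylsilane
Conditions: tributyl(vinyl)stannane, Pd(PPh3)4 (5 mol %), CuI (10 mol %), LiCl, DMF, 60 °C
Reagents that add atoms: tributyl(vinyl)stannane, C=C[Sn](CCCC)(CCCC)CCCC
Why: Stille coupling (oxidative addition of the enol triflate to zerovalent palladium, LiCl/CuI-assisted transmetallation, reductive elimination), a reaction that tolerates hindered cycloalkenyl triflates and both silyl ethers.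

Step 9
Reactants: 11 tert-butyl{[(1S,2S)-3-ethenyl-2,4-dimethyl-2-[(trimethylsilyl)oxy]cyclohex-3-en-1-yl]oxy}dimethylsilane
Product: 12 (1S,6S)-6-[(tert-butyldimethylsilyl)oxy]-2-ethenyl-1,3-dimethylcyclohex-2-en-1-ol
Conditions: K2CO3, MeOH, rt
Reagents that add atoms: none
Why: Base-mediated methanolysis removes the trimethylsilyl ether only (the TBS ether is stable), and the basic medium avoids ionisation of the dienylic tertiary alcohol.

Step 10
Reactants: 12 (1S,6S)-6-[(tert-butyldimethylsilyl)oxy]-2-ethenyl-1,3-dimethylcyclohex-2-en-1-ol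
Product: 13 (1R,2S,3S,6R)-3-[(tert-butyldimethylsilyl)oxy]-1-ethenyl-2,6-dimethylbicyclo[4.1.0]heptan-2-ol
Conditions: Et2Zn, CH2I2, CH2Cl2, 0 °C → rt
Reagents that add atoms: diiodomethane, ICI
Why: Hydroxyl-directed Simmons–Smith cyclopropanation in which the zinc alkoxide of the C4 carbinol delivers the methylene to the adjacent, electron-rich tetrasubstituted C5=C10 alkene on its own (α) face, which fixes C10 and C5 and should spare the less nucleophilic vinyl group when the carbenoid excess is limited.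

Step 11
Reactants: 13 (1R,2S,3S,6R)-3-[(tert-butyldimethylsilyl)oxy]-1-ethenyl-2,6-dimethylbicyclo[4.1.0]heptan-2-ol; 14 carbon monoxide
Product: 15 (5S,6S,8aR)-6-[(tert-butyldimethylsilyl)oxy]-5-hydroxy-5,8a-dimethyl-3,5,6,7,8,8a-hexahydronaphthalen-2(1H)-one
Conditions: [Rh(CO)2Cl]2 (5 mol %), CO (1 atm), toluene, 80 °C
Reagents that add atoms: none
Why: Rhodium-catalysed [5+1] cycloaddition of a vinylcyclopropane with CO, a known route to β,γ-cyclohexenones: monovalent rhodium binds the vinyl group, adds oxidatively into the proximal C5–C9 bond to give a rhodacycle σ-bound at C9 and η3-bound over C5–C6–C7, CO inserts into the Rh–C9 bond and reductive elimination joins the acyl carbon C8 to C7. Ring B is thus closed by C–C reductive elimination from the acyl(allyl)rhodium metallacycle, a formal [5+1] annulation that makes the C8–C9 and C7–C8 bonds. No stereocentre is formed, because C10 was fixed in step 10 and C5 becomes trigonal. The step needs cleavage of C5–C9 and not of the ring-fusion bond C5–C10: C9 is the only unsubstituted cyclopropane carbon and lies exposed on the α face next to the C4 hydroxyl, whereas opening C5–C10 would put rhodium on a quaternary carbon and lead to a bridged ring with a strained bridgehead alkene. It also needs the alkene to stay at C5=C6, which the neutral, base-free medium should ensure.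

Step 12
Reactants: 15 (5S,6S,8aR)-6-[(tert-butyldimethylsilyl)oxy]-5-hydroxy-5,8a-dimethyl-3,5,6,7,8,8a-hexahydronaphthalen-2(1H)-one
Product: 16 (5S,6S,8aR)-6-[(tert-butyldimethylsilyl)oxy]-5,8a-dimethyl-5-[(trimethylsilyl)oxy]-3,5,6,7,8,8a-hexahydronaphthalen-2(1H)-one
Conditions: 1-(trimethylsilyl)imidazole, CH2Cl2, rt
Reagents that add atoms: 1-(trimethylsilyl)imidazole, C[Si](C)(C)n1ccnc1
Why: Silylation of the tertiary C4 hydroxyl under nearly neutral conditions, which should not move the β,γ-double bond, and which distinguishes C4–O from the C11 hydroxyl made in step 13.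

Step 13
Reactants: 16 (5S,6S,8aR)-6-[(tert-butyldimethylsilyl)oxy]-5,8a-dimethyl-5-[(trimethylsilyl)oxy]-3,5,6,7,8,8a-hexahydronaphthalen-2(1H)-one
Product: 19 (5S,6S,8aR)-6-[(tert-butyldimethylsilyl)oxy]-3-(2-hydroxypropan-2-yl)-5,8a-dimethyl-5-[(trimethylsilyl)oxy]-3,5,6,7,8,8a-hexahydronaphthalen-2(1H)-one (C3 epimers), via lithium dienolate 17 (not isolated), via lithium aldolate 18 (not isolated)
Conditions: LiN(iPr)2, THF, −78 °C; acetone, −78 °C; AcOH, −78 °C
Reagents that add atoms: acetone, CC(C)=O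
Why: Aldol addition in which the doubly activated C7–H (α to the ketone and allylic) is removed selectively and the lithium dienolate attacks acetone through its α-carbon C7 (the γ-carbon C5 is fully substituted); the C7 configuration does not matter because C7 becomes trigonal in step 15.

Step 14
Reactants: 19 (5S,6S,8aR)-6-[(tert-butyldimethylsilyl)oxy]-3-(2-hydroxypropan-2-yl)-5,8a-dimethyl-5-[(trimethylsilyl)oxy]-3,5,6,7,8,8a-hexahydronaphthalen-2(1H)-one (C3 epimers)
Product: 20 (5S,6S,8aR)-6-[(tert-butyldimethylsilyl)oxy]-3-{2-[(tert-butyldimethylsilyl)oxy]propan-2-yl}-5,8a-dimethyl-5-[(trimethylsilyl)oxy]-3,5,6,7,8,8a-hexahydronaphthalen-2(1H)-one (C3 epimers)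
Conditions: TBSOTf, 2,6-lutidine, CH2Cl2, −78 → 0 °C
Reagents that add atoms: tert-butyldimethylsilyl trifluoromethanesulfonate, CC(C)(C)[Si](C)(C)OS(=O)(=O)C(F)(F)F
Why: Silyl triflate silylation of the tertiary aldol hydroxyl, which blocks retro-aldol cleavage in step 15 and gives C11–O a robust group distinct from those on C3 and C4.

Step 15
Reactants: 20 (5S,6S,8aR)-6-[(tert-butyldimethylsilyl)oxy]-3-{2-[(tert-butyldimethylsilyl)oxy]propan-2-yl}-5,8a-dimethyl-5-[(trimethylsilyl)oxy]-3,5,6,7,8,8a-hexahydronaphthalen-2(1H)-one (C3 epimers)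
Product: 21 (4aR,5S,6S,8aR)-6-[(tert-butyldimethylsilyl)oxy]-3-{2-[(tert-butyldimethylsilyl)oxy]propan-2-yl}-5,8a-dimethyl-5-[(trimethylsilyl)oxy]-4a,5,6,7,8,8a-hexahydronaphthalen-2(1H)-one
Conditions: DBU (0.5 equiv), CH2Cl2, rt
Reagents that add atoms: none
Why: Base-catalysed isomerisation of the β,γ- to the α,β-unsaturated ketone through the dienolate, in which γ-protonation at C5 should occur on the α face, opposite the axial methyl groups on C4 and C10 that flank it, to give the trans ring fusion (5α-H).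

Step 16
Reactants: 21 (4aR,5S,6S,8aR)-6-[(tert-butyldimethylsilyl)oxy]-3-{2-[(tert-butyldimethylsilyl)oxy]propan-2-yl}-5,8a-dimethyl-5-[(trimethylsilyl)oxy]-4a,5,6,7,8,8a-hexahydronaphthalen-2(1H)-one
Product: 22 (4aR,5S,6S,8aR)-3-{2-[(tert-butyldimethylsilyl)oxy]propan-2-yl}-5,6-dihydroxy-5,8a-dimethyl-4a,5,6,7,8,8a-hexahydronaphthalen-2(1H)-one
Conditions: HF·pyridine, pyridine, THF, 0 °C → rt
Reagents that add atoms: none
Why: Acidic fluoride desilylation graded by sterics: the trimethylsilyl ether and the secondary TBS ether are cleaved, the shielded tertiary TBS ether on C11 should survive, and the non-basic medium leaves C5 untouched.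

Step 17
Reactants: 23 tiglic acid [(E)-2-methylbut-2-enoic acid]
Product: 24 (E)-2-methylbut-2-en-1-ol
Conditions: LiAlH4, Et2O, 0 °C → rt; aqueous work-up
Reagents that add atoms: none
Why: Hydride reduction of the carboxylic acid to the allylic alcohol with retention of the (E) geometry, which gives the substrate class best suited to asymmetric epoxidation.

Step 18
Reactants: 24 (E)-2-methylbut-2-en-1-ol
Product: 25 [(2R,3R)-2,3-dimethyloxiran-2-yl]methanol
Conditions: Ti(OiPr)4, D-(−)-diethyl tartrate, tBuOOH, 4 Å molecular sieves, CH2Cl2, −20 °C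
Reagents that add atoms: tert-butyl hydroperoxide, CC(C)(C)OO
Why: Sharpless asymmetric epoxidation, in which the titanium–D-tartrate complex delivers oxygen to the face of the (E)-allylic alcohol that gives the (2R,3R)-epoxy alcohol, so both stereocentres are set by the catalyst.

Step 19
Reactants: 25 [(2R,3R)-2,3-dimethyloxiran-2-yl]methanol
Product: 26 (2S,3R)-2,3-dimethyloxirane-2-carboxylic acid
Conditions: RuCl3·xH2O (2 mol %), NaIO4, CCl4/MeCN/H2O, rt
Reagents that add atoms: water, O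
Why: RuO4 oxidation (generated from RuCl3 and NaIO4) of the primary alcohol to the acid without opening the epoxide; the change of the C2 descriptor from R to S reflects only the new substituent priorities.

Step 20
Reactants: 22 (4aR,5S,6S,8aR)-3-{2-[(tert-butyldimethylsilyl)oxy]propan-2-yl}-5,6-dihydroxy-5,8a-dimethyl-4a,5,6,7,8,8a-hexahydronaphthalen-2(1H)-one; 26 (2S,3R)-2,3-dimethyloxirane-2-carboxylic acid
Product: 27 (1S,2S,4aR,8aR)-7-{2-[(tert-butyldimethylsilyl)oxy]propan-2-yl}-1-hydroxy-1,4a-dimethyl-6-oxo-1,2,3,4,4a,5,6,8a-octahydronaphthalen-2-yl (2S,3R)-2,3-dimethyloxirane-2-carboxylate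
Conditions: DCC, DMAP, CH2Cl2, 0 °C → rt
Reagents that add atoms: none
Why: Steglich esterification in which only the secondary C3 hydroxyl is acylated (the tertiary C4 hydroxyl and the silylated C11 oxygen are inert), and the acid has no α-hydrogen, so its stereocentres cannot epimerise.

Step 21
Reactants: 27 (1S,2S,4aR,8aR)-7-{2-[(tert-butyldimethylsilyl)oxy]propan-2-yl}-1-hydroxy-1,4a-dimethyl-6-oxo-1,2,3,4,4a,5,6,8a-octahydronaphthalen-2-yl (2S,3R)-2,3-dimethyloxirane-2-carboxylate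
Product: 28 (1S,2S,4aR,8aR)-1-acetoxy-7-{2-[(tert-butyldimethylsilyl)oxy]propan-2-yl}-1,4a-dimethyl-6-oxo-1,2,3,4,4a,5,6,8a-octahydronaphthalen-2-yl (2S,3R)-2,3-dimethyloxirane-2-carboxylate
Conditions: Ac2O, DMAP, Et3N, CH2Cl2, 40 °C
Reagents that add atoms: acetic anhydride, CC(=O)OC(C)=O
Why: DMAP-catalysed acetylation of the tertiary C4 alcohol, now the only free hydroxyl; the epoxy ester, enone and tertiary silyl ether tolerate the mildly basic medium, and migration of the C3 ester to the tertiary oxygen is uphill.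

Step 22
Reactants: 28 (1S,2S,4aR,8aR)-1-acetoxy-7-{2-[(tert-butyldimethylsilyl)oxy]propan-2-yl}-1,4a-dimethyl-6-oxo-1,2,3,4,4a,5,6,8a-octahydronaphthalen-2-yl (2S,3R)-2,3-dimethyloxirane-2-carboxylate
Product: 29 (1S,2S,4aR,8aR)-1-acetoxy-7-{2-[(tert-butyldimethylsilyl)oxy]propan-2-yl}-1,4a-dimethyl-6-oxo-1,2,3,4,4a,5,6,8a-octahydronaphthalen-2-yl (2R,3S)-3-chloro-2-hydroxy-2-methylbutanoate
Conditions: HCl (4 M in 1,4-dioxane), CH2Cl2, 0 °C
Reagents that add atoms: hydrogen chloride, Cl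
Why: Acid-promoted SN2 opening of the epoxide, in which chloride attacks the secondary C3′ with inversion (C2′ is quaternary and deactivated by the ester carbonyl), turning the (2S,3R)-epoxide into the (2R,3S)-3-chloro-2-hydroxy ester.

Step 23
Reactants: 29 (1S,2S,4aR,8aR)-1-acetoxy-7-{2-[(tert-butyldimethylsilyl)oxy]propan-2-yl}-1,4a-dimethyl-6-oxo-1,2,3,4,4a,5,6,8a-octahydronaphthalen-2-yl (2R,3S)-3-chloro-2-hydroxy-2-methylbutanoate
Product: 30 (1S,2S,4aR,8aR)-1-acetoxy-7-(2-hydroxypropan-2-yl)-1,4a-dimethyl-6-oxo-1,2,3,4,4a,5,6,8a-octahydronaphthalen-2-yl (2R,3S)-3-chloro-2-hydroxy-2-methylbutanoate (CNP0119872.1)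
Conditions: HF (48 % aq.), MeCN, 0 °C → rt
Reagents that add atoms: none
Why: Acidic fluoride cleavage of the tertiary silyl ether; the acetate, chlorohydrin ester and enone are stable to aqueous HF, and no base is present that could close the chlorohydrin back to the epoxide.

**Compound list**
1 | 2-methylcyclohex-2-en-1-one | CC1=CCCCC1=O | starting material
2 | (1S)-2-methylcyclohex-2-en-1-ol | O[C@H]1CCCC=C1C | intermediate
3 | tert-butyldimethyl{[(1S)-2-methylcyclohex-2-en-1-yl]oxy}silane | CC(C)(C)[Si](C)(C)O[C@H]1CCCC=C1C | intermediate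
4 | (1S,2S,3S)-3-[(tert-butyldimethylsilyl)oxy]-2-methylcyclohexane-1,2-diol (both hydroxyls trans to the silyloxy group) | O[C@]1(C)[C@@H](O[Si](C)(C)C(C)(C)C)CCC[C@@H]1O | intermediate
5 | (2R,3S)-3-[(tert-butyldimethylsilyl)oxy]-2-hydroxy-2-methylcyclohexan-1-one | O[C@]1(C)[C@@H](O[Si](C)(C)C(C)(C)C)CCCC1=O | intermediate
6 | (2R,3S)-3-[(tert-butyldimethylsilyl)oxy]-2-methyl-2-[(trimethylsilyl)oxy]cyclohexan-1-one | C[Si](C)(C)O[C@]1(C)[C@@H](O[Si](C)(C)C(C)(C)C)CCCC1=O | intermediate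
7 | lithium (5S,6R)-5-[(tert-butyldimethylsilyl)oxy]-6-methyl-6-[(trimethylsilyl)oxy]cyclohex-1-en-1-olate (enolate of 6, not isolated) | C[Si](C)(C)O[C@]1(C)[C@@H](O[Si](C)(C)C(C)(C)C)CCC=C1O[Li] | intermediate
8 | (2R,3S)-3-[(tert-butyldimethylsilyl)oxy]-2,6-dimethyl-2-[(trimethylsilyl)oxy]cyclohexan-1-one (C6 epimers) | C[Si](C)(C)O[C@]1(C)[C@@H](O[Si](C)(C)C(C)(C)C)CCC(C)C1=O | intermediate
9 | potassium (5S,6R)-5-[(tert-butyldimethylsilyl)oxy]-2,6-dimethyl-6-[(trimethylsilyl)oxy]cyclohex-1-en-1-olate (enolate of 8, not isolated) | C[Si](C)(C)O[C@]1(C)[C@@H](O[Si](C)(C)C(C)(C)C)CCC(C)=C1O[K] | intermediate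
10 | (5S,6R)-5-[(tert-butyldimethylsilyl)oxy]-2,6-dimethyl-6-[(trimethylsilyl)oxy]cyclohex-1-en-1-yl trifluoromethanesulfonate | C[Si](C)(C)O[C@]1(C)[C@@H](O[Si](C)(C)C(C)(C)C)CCC(C)=C1OS(=O)(=O)C(F)(F)F | intermediate
11 | tert-butyl{[(1S,2S)-3-ethenyl-2,4-dimethyl-2-[(trimethylsilyl)oxy]cyclohex-3-en-1-yl]oxy}dimethylsilane | C[Si](C)(C)O[C@]1(C)[C@@H](O[Si](C)(C)C(C)(C)C)CCC(C)=C1C=C | intermediate
12 | (1S,6S)-6-[(tert-butyldimethylsilyl)oxy]-2-ethenyl-1,3-dimethylcyclohex-2-en-1-ol | O[C@]1(C)[C@@H](O[Si](C)(C)C(C)(C)C)CCC(C)=C1C=C | intermediate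
13 | (1R,2S,3S,6R)-3-[(tert-butyldimethylsilyl)oxy]-1-ethenyl-2,6-dimethylbicyclo[4.1.0]heptan-2-ol (cyclopropane CH2 syn to the C2 hydroxyl) | O[C@]1(C)[C@@H](O[Si](C)(C)C(C)(C)C)CC[C@]2(C)C[C@@]21C=C | intermediate
14 | carbon monoxide | [C-]#[O+] | starting material
15 | (5S,6S,8aR)-6-[(tert-butyldimethylsilyl)oxy]-5-hydroxy-5,8a-dimethyl-3,5,6,7,8,8a-hexahydronaphthalen-2(1H)-one | O[C@]1(C)[C@@H](O[Si](C)(C)C(C)(C)C)CC[C@]2(C)CC(=O)CC=C21 | intermediate
16 | (5S,6S,8aR)-6-[(tert-butyldimethylsilyl)oxy]-5,8a-dimethyl-5-[(trimethylsilyl)oxy]-3,5,6,7,8,8a-hexahydronaphthalen-2(1H)-one | C[Si](C)(C)O[C@]1(C)[C@@H](O[Si](C)(C)C(C)(C)C)CC[C@]2(C)CC(=O)CC=C21 | intermediate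
17 | lithium dienolate of 16 (O–Li on C8; C7=C8 and C5=C6; not isolated) | C[Si](C)(C)O[C@]1(C)[C@@H](O[Si](C)(C)C(C)(C)C)CC[C@]2(C)CC(O[Li])=CC=C21 | intermediate
18 | lithium aldolate (O–Li on C11; C7 epimers; not isolated) | C[Si](C)(C)O[C@]1(C)[C@@H](O[Si](C)(C)C(C)(C)C)CC[C@]2(C)CC(=O)C(C(C)(C)O[Li])C=C21 | intermediate
19 | (5S,6S,8aR)-6-[(tert-butyldimethylsilyl)oxy]-3-(2-hydroxypropan-2-yl)-5,8a-dimethyl-5-[(trimethylsilyl)oxy]-3,5,6,7,8,8a-hexahydronaphthalen-2(1H)-one (C3 epimers) | C[Si](C)(C)O[C@]1(C)[C@@H](O[Si](C)(C)C(C)(C)C)CC[C@]2(C)CC(=O)C(C(C)(C)O)C=C21 | intermediate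
20 | (5S,6S,8aR)-6-[(tert-butyldimethylsilyl)oxy]-3-{2-[(tert-butyldimethylsilyl)oxy]propan-2-yl}-5,8a-dimethyl-5-[(trimethylsilyl)oxy]-3,5,6,7,8,8a-hexahydronaphthalen-2(1H)-one (C3 epimers) | C[Si](C)(C)O[C@]1(C)[C@@H](O[Si](C)(C)C(C)(C)C)CC[C@]2(C)CC(=O)C(C(C)(C)O[Si](C)(C)C(C)(C)C)C=C21 | intermediate
21 | (4aR,5S,6S,8aR)-6-[(tert-butyldimethylsilyl)oxy]-3-{2-[(tert-butyldimethylsilyl)oxy]propan-2-yl}-5,8a-dimethyl-5-[(trimethylsilyl)oxy]-4a,5,6,7,8,8a-hexahydronaphthalen-2(1H)-one | C[Si](C)(C)O[C@]1(C)[C@@H](O[Si](C)(C)C(C)(C)C)CC[C@]2(C)CC(=O)C(C(C)(C)O[Si](C)(C)C(C)(C)C)=C[C@H]21 | intermediate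
22 | (4aR,5S,6S,8aR)-3-{2-[(tert-butyldimethylsilyl)oxy]propan-2-yl}-5,6-dihydroxy-5,8a-dimethyl-4a,5,6,7,8,8a-hexahydronaphthalen-2(1H)-one | O[C@]1(C)[C@@H](O)CC[C@]2(C)CC(=O)C(C(C)(C)O[Si](C)(C)C(C)(C)C)=C[C@H]21 | intermediate
23 | tiglic acid, (E)-2-methylbut-2-enoic acid | C/C=C(\C)C(=O)O | starting material
24 | (E)-2-methylbut-2-en-1-ol | C/C=C(\C)CO | intermediate
25 | [(2R,3R)-2,3-dimethyloxiran-2-yl]methanol | OC[C@@]1(C)O[C@@H]1C | intermediate
26 | (2S,3R)-2,3-dimethyloxirane-2-carboxylic acid | OC(=O)[C@@]1(C)O[C@@H]1C | intermediate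
27 | (1S,2S,4aR,8aR)-7-{2-[(tert-butyldimethylsilyl)oxy]propan-2-yl}-1-hydroxy-1,4a-dimethyl-6-oxo-1,2,3,4,4a,5,6,8a-octahydronaphthalen-2-yl (2S,3R)-2,3-dimethyloxirane-2-carboxylate | O[C@]1(C)[C@@H](OC(=O)[C@@]3(C)O[C@@H]3C)CC[C@]2(C)CC(=O)C(C(C)(C)O[Si](C)(C)C(C)(C)C)=C[C@H]21 | intermediate
28 | (1S,2S,4aR,8aR)-1-acetoxy-7-{2-[(tert-butyldimethylsilyl)oxy]propan-2-yl}-1,4a-dimethyl-6-oxo-1,2,3,4,4a,5,6,8a-octahydronaphthalen-2-yl (2S,3R)-2,3-dimethyloxirane-2-carboxylate | CC(=O)O[C@]1(C)[C@@H](OC(=O)[C@@]3(C)O[C@@H]3C)CC[C@]2(C)CC(=O)C(C(C)(C)O[Si](C)(C)C(C)(C)C)=C[C@H]21 | intermediate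
29 | (1S,2S,4aR,8aR)-1-acetoxy-7-{2-[(tert-butyldimethylsilyl)oxy]propan-2-yl}-1,4a-dimethyl-6-oxo-1,2,3,4,4a,5,6,8a-octahydronaphthalen-2-yl (2R,3S)-3-chloro-2-hydroxy-2-methylbutanoate | CC(=O)O[C@]1(C)[C@@H](OC(=O)[C@@](C)(O)[C@H](C)Cl)CC[C@]2(C)CC(=O)C(C(C)(C)O[Si](C)(C)C(C)(C)C)=C[C@H]21 | intermediate
30 | (1S,2S,4aR,8aR)-1-acetoxy-7-(2-hydroxypropan-2-yl)-1,4a-dimethyl-6-oxo-1,2,3,4,4a,5,6,8a-octahydronaphthalen-2-yl (2R,3S)-3-chloro-2-hydroxy-2-methylbutanoate (CNP0119872.1) | CC(=O)O[C@]1(C)[C@@H](OC(=O)[C@@](C)(O)[C@H](C)Cl)CC[C@]2(C)CC(=O)C(C(C)(C)O)=C[C@H]21 | target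

**Step count**
Total: 23 steps (20 in the main line, 3 for acid 26).
Longest linear sequence: 20 steps (1 to 30 through steps 1–16 and 20–23).

**The three steps most likely to fail**

Step 11 (the [5+1] carbonylation). Oxidative addition into the fully substituted, hindered cyclopropane may be slow; the rhodacycle may be diverted by β-hydride elimination to ring-opened dienes; or the alkene may drift into conjugation under the reaction conditions and spoil the C7 selectivity of step 13. The fallback leaves catalytic rhodium for a stoichiometric iron template. It sets out from 13: irradiation with Fe(CO)5 under CO (1 atm, 2-propanol, room temperature) should first bind the vinyl group to an iron tetracarbonyl fragment, then open the proximal C5–C9 bond to a σ-alkyl/η3-allyl iron carbonyl that takes up CO and collapses to the cyclohexenone at ambient temperature, away from the thermal side reactions. It comes back to the route at 15 and makes no new isolated compound.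

Step 10 (directed cyclopropanation). The carbenoid may lose site selectivity and methylenate the vinyl group (or both alkenes), or react sluggishly at the tetrasubstituted alkene. The fallback carries the vinyl group as an alkyne, which zinc carbenoids leave alone. It sets out from triflate 10: Sonogashira coupling with ethynyltrimethylsilane (PdCl2(PPh3)2, CuI, Et3N) should give tert-butyl{[(1S,2S)-2,4-dimethyl-2-[(trimethylsilyl)oxy]-3-[(trimethylsilyl)ethynyl]cyclohex-3-en-1-yl]oxy}dimethylsilane F1. K2CO3/MeOH then removes both trimethylsilyl groups to give (1S,6S)-6-[(tert-butyldimethylsilyl)oxy]-2-ethynyl-1,3-dimethylcyclohex-2-en-1-ol F2. Hydroxyl-directed Simmons–Smith reaction (Et2Zn, CH2I2) on its only alkene gives (1S,2S,3S,6R)-3-[(tert-butyldimethylsilyl)oxy]-1-ethynyl-2,6-dimethylbicyclo[4.1.0]heptan-2-ol F3. Semihydrogenation (H2, Pd/CaCO3 poisoned with Pb(OAc)2, quinoline) returns to the route at 13.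

Step 13 (acetone aldol at C7). The ketone–ketone aldol equilibrium of a stabilised dienolate may be unfavourable, with retro-aldol cleavage on quench or warming, or proton transfer may compete. The fallback brings C11 in with the alkene partner so that no aldol is needed. Commercial 2-methylbut-3-yn-2-ol is silylated (TBSOTf, 2,6-lutidine) to tert-butyldimethyl[(2-methylbut-3-yn-2-yl)oxy]silane F4 and hydrostannylated (Bu3SnH, PdCl2(PPh3)2) to tert-butyldimethyl{[(3E)-2-methyl-4-(tributylstannyl)but-3-en-2-yl]oxy}silane F5. The fallback then sets out from triflate 10: Stille coupling with F5 under the conditions of step 8 should give tert-butyl{[(1S,2S)-3-[(1E)-3-[(tert-butyldimethylsilyl)oxy]-3-methylbut-1-en-1-yl]-2,4-dimethyl-2-[(trimethylsilyl)oxy]cyclohex-3-en-1-yl]oxy}dimethylsilane F6. K2CO3/MeOH gives (1S,6S)-6-[(tert-butyldimethylsilyl)oxy]-2-[(1E)-3-[(tert-butyldimethylsilyl)oxy]-3-methylbut-1-en-1-yl]-1,3-dimethylcyclohex-2-en-1-ol F7. Directed Simmons–Smith reaction, now helped by the hindered second alkene, gives (1R,2S,3S,6R)-3-[(tert-butyldimethylsilyl)oxy]-1-[(1E)-3-[(tert-butyldimethylsilyl)oxy]-3-methylbut-1-en-1-yl]-2,6-dimethylbicyclo[4.1.0]heptan-2-ol F8. Carbonylation as in step 11 gives (5S,6S,8aR)-6-[(tert-butyldimethylsilyl)oxy]-3-{2-[(tert-butyldimethylsilyl)oxy]propan-2-yl}-5-hydroxy-5,8a-dimethyl-3,5,6,7,8,8a-hexahydronaphthalen-2(1H)-one F9. Silylation with 1-(trimethylsilyl)imidazole returns to the route at 20.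

**Further compounds**
F0 | step 11 | none | none
F1 | step 10 | tert-butyl{[(1S,2S)-2,4-dimethyl-2-[(trimethylsilyl)oxy]-3-[(trimethylsilyl)ethynyl]cyclohex-3-en-1-yl]oxy}dimethylsilane | C[Si](C)(C)O[C@]1(C)[C@@H](O[Si](C)(C)C(C)(C)C)CCC(C)=C1C#C[Si](C)(C)C
F2 | step 10 | (1S,6S)-6-[(tert-butyldimethylsilyl)oxy]-2-ethynyl-1,3-dimethylcyclohex-2-en-1-ol | O[C@]1(C)[C@@H](O[Si](C)(C)C(C)(C)C)CCC(C)=C1C#C
F3 | step 10 | (1S,2S,3S,6R)-3-[(tert-butyldimethylsilyl)oxy]-1-ethynyl-2,6-dimethylbicyclo[4.1.0]heptan-2-ol | O[C@]1(C)[C@@H](O[Si](C)(C)C(C)(C)C)CC[C@]2(C)C[C@@]21C#C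
F4 | step 13 | tert-butyldimethyl[(2-methylbut-3-yn-2-yl)oxy]silane | C#CC(C)(C)O[Si](C)(C)C(C)(C)C
F5 | step 13 | tert-butyldimethyl{[(3E)-2-methyl-4-(tributylstannyl)but-3-en-2-yl]oxy}silane | CCCC[Sn](CCCC)(CCCC)/C=C/C(C)(C)O[Si](C)(C)C(C)(C)C
F6 | step 13 | tert-butyl{[(1S,2S)-3-[(1E)-3-[(tert-butyldimethylsilyl)oxy]-3-methylbut-1-en-1-yl]-2,4-dimethyl-2-[(trimethylsilyl)oxy]cyclohex-3-en-1-yl]oxy}dimethylsilane | C[Si](C)(C)O[C@]1(C)[C@@H](O[Si](C)(C)C(C)(C)C)CCC(C)=C1/C=C/C(C)(C)O[Si](C)(C)C(C)(C)C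
F7 | step 13 | (1S,6S)-6-[(tert-butyldimethylsilyl)oxy]-2-[(1E)-3-[(tert-butyldimethylsilyl)oxy]-3-methylbut-1-en-1-yl]-1,3-dimethylcyclohex-2-en-1-ol | O[C@]1(C)[C@@H](O[Si](C)(C)C(C)(C)C)CCC(C)=C1/C=C/C(C)(C)O[Si](C)(C)C(C)(C)C
F8 | step 13 | (1R,2S,3S,6R)-3-[(tert-butyldimethylsilyl)oxy]-1-[(1E)-3-[(tert-butyldimethylsilyl)oxy]-3-methylbut-1-en-1-yl]-2,6-dimethylbicyclo[4.1.0]heptan-2-ol | O[C@]1(C)[C@@H](O[Si](C)(C)C(C)(C)C)CC[C@]2(C)C[C@@]21/C=C/C(C)(C)O[Si](C)(C)C(C)(C)C
F9 | step 13 | (5S,6S,8aR)-6-[(tert-butyldimethylsilyl)oxy]-3-{2-[(tert-butyldimethylsilyl)oxy]propan-2-yl}-5-hydroxy-5,8a-dimethyl-3,5,6,7,8,8a-hexahydronaphthalen-2(1H)-one (C3 epimers) | O[C@]1(C)[C@@H](O[Si](C)(C)C(C)(C)C)CC[C@]2(C)CC(=O)C(C(C)(C)O[Si](C)(C)C(C)(C)C)C=C21
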